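**Remarks on the chemistry (assumptions)**
- The numbering of the target is used for every intermediate: ring C1, C5, C6, C7, C8, C9, C10; side chain C2(=O)–C3–C4(OH)–C15; C14 is the methyl on C10; lactone C12(=O)–C11(=C13). β is the face of the C9 hydroxyl, α the opposite face. In this numbering the target is 1S,4S,5S,6R,7S,9R,10S and carries an (R)-2-methylbutanoate.
- Mal = C(CH2Cl)(CO2t-Bu)2, the masked C11–C13 unit.
- Compounds 1, 2, 6, 17 and 19 are taken to be commercial.
- The enantiomer of Rh2(PTAD)4 that gives the bridgehead configuration drawn is used in step 5.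

## The problem

The target 30 is a cycloheptane (C1, C5–C10) cis-fused at C6/C7 to an α-methylene-γ-butyrolactone. C1 is a tertiary α-ketol carrying the (S)-3-hydroxybutanoyl chain, C5 carries an (R)-2-methylbutanoate, C9 a free hydroxyl and C10 a methyl group. Six ring stereocentres (C1, C5, C6, C7, C9, C10) sit on a conformationally mobile seven-membered ring, where induction from one centre to the next is unreliable. C4 and the ester α-carbon are remote and are best bought. The relative pattern is C9–O β, C10–Me α, C1–OH α with the acyl group β, C5–O β, C6–O α and C7–C11 α. The methylene lactone (Michael acceptor), the β-hydroxy ketone (retro-aldol, dehydration), the tertiary α-ketol (ketol shift) and the epimerisable ester next to a free hydroxyl forbid strong base, hydride or hydrogenation late in the route.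

The feature that makes the key step possible is the C6–C7–C8–C9 edge. Both ends carry oxygen, C7 carries the carbon branch C11 and C8 is CH2. This is the atom pattern of a 3-substituted furan whose oxygen can bridge C6 and C9, while C5–C1–C10, with oxygen on the central C1, is a three-carbon oxyallyl (vinylcarbenoid) partner. In the resulting 8-oxabicyclo[3.2.1]octane (ether bridge on the β face) H7, the C1 side chain and the C5 oxygen lie on the exo (β) face and the C10 methyl is equatorial (α). The one centre that does not fit, C6–O α, is trans-1,4 to C9–O, which is exactly what an SN2 displacement of the bridge oxygen at C6 by the lactone carbonyl delivers.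

## Retrosynthesis

**30 ⇒ 28.** The C11=C13 double bond is cut. The methylene is stored as the quaternary unit C11(CO2H)(CH2Cl) of 28 and released by dehalodecarboxylation under bicarbonate. The usual enolate methylenation of a lactone would need strong base in the presence of a ketone and an epimerisable ester. The precursor has no acidic C–H at C11, so it can be carried from the first step.

**28 ⇒ 26.** The lactone O–C6 bond is cut and C6 is reconnected to the C9 oxygen, giving the oxabicycle 26. A lactonisation of a free 6-alcohol would need retention at C6 and a separately protected 9-hydroxyl. The ether bridge supplies the C9 oxygen with retention and acts as leaving group at C6. The forward reaction must be an acid-triggered intramolecular SN2 by an ester carbonyl of the Mal group, with inversion at C6.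

**26 ⇒ 24 ⇒ 18 + 22.** The C1–C2 bond is cut. A 2-lithioalkene from 22 carries C4 from the chiral pool, and ozonolysis of 24 then gives the ketone 26. An aldol of a methyl ketone would leave C4 to reagent control, and an alkyne would leave the hydration regiochemistry open. The addition must occur on the exo face of the C1 ketone of 18 and prefer the ketone over three esters.

**18 ⇒ 16 ⇒ 14.** The C5–O bond is cut. The kinetic enolate of ketone 14 forms at the CH2 group C5, not at the methine C10, and is hydroxylated on the exo face to give 16. Esterification with 17 at this stage, when no other hydroxyl exists, gives 18.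

**14 ⇒ 12 ⇒ 10.** The C10–CH3 bond and the C7–H bond are cut. The β-keto ester hidden in 10 places the methyl group on C10 without any regiochemical question (12). Hydrogenolysis of the benzyl ester, decarboxylation and exo hydrogenation of C7=C8 then give 14.

**10 ⇒ 5 + 8 (key step).** The C5–C6 and C9–C10 bonds are cut in a formal [4+3] annulation of furan 5 with the vinylcarbenoid from 8. A cationic oxyallyl cycloaddition would make the same bonds but give a racemate. Here a chiral catalyst sets the absolute configuration, and both partners are achiral compounds made in two steps each. The forward step must be selective for the unhindered furan edge, must not unravel the furan and must be enantioselective.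

**5, 8 and 22.** Furan 5 comes from 1 and 2 by arylation (3) and chloromethylation. Diazo compound 8 comes from 6 through 7. Vinyl bromide 22 comes from 19 through 20.

## Roads not taken

**Alternative 1:** The most obvious cut is C6–C7 together with the lactone C–O bond. The forward key step is an intramolecular Barbier-type allylation (Zn or CrCl2) of the ω-formyl allylic bromide A1, closing the seven-membered ring and the methylene lactone at once. A1 needs C1, C5, C9 and C10, including a tertiary carbinol flanked by two stereocentres, to be set in an open chain by a long aldol sequence. The cis or trans outcome of a seven-membered closure depends on the substrate. The sensitive ketol and aldol units must also pass through a metal-mediated step. The chosen plan sets the same centres on a rigid bicycle from two achiral pieces.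

**Alternative 2:** The cis-1,4 oxygens on C5 and C9 could be bridged instead. The forward key step is a [4+3] cycloaddition of 3-methylfuran with an alkoxy-substituted oxyallyl cation, giving A2 with C6–O equatorial and a C7 ketone for the lactone. One ether oxygen cannot serve both C5 and C9 with retention, so one C–O bond must be remade by redox chemistry after the template is gone. The orientation of 3-methylfuran toward an unsymmetrical cation is also uncontrolled. In the chosen plan the bridge joins the trans pair C6/C9, so the single inversion is productive.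

**Alternative 3:** The ring could be bought as cyclohepta-1,3-diene and cut at C10–C14 and C1–C2. The forward key steps are photooxygenation to the meso endoperoxide A3, enantioselective Kornblum–DeLaMare rearrangement to A4, and conjugate addition of a methyl cuprate with an aldol trap of the enolate. C6 and C7 arrive as unfunctionalised CH2 groups. The trap places the carbon chain on C1 anti to the methyl group, so the hydroxyl would have to enter syn to it afterwards. Every later centre relies on a flexible ring. The chosen plan has functionality on every ring carbon after the key step and a template for all six centres.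

Key step: step 5

## Steps

Step 1
Reactants: 1 3-bromofuran; 2 di-tert-butyl malonate
Product: 3 di-tert-butyl 2-(furan-3-yl)malonate
Conditions: Pd(dba)2 (2 mol %), P(t-Bu)3 (4 mol %), K3PO4, toluene, 70 °C
Reagents that add atoms: none
Why: Palladium-catalysed α-arylation of a malonate (Hartwig–Buchwald type); the bulky tert-butyl esters prevent diarylation, and no stereocentre is formed.

Step 2
Reactants: 3 di-tert-butyl 2-(furan-3-yl)malonate
Product: 5 di-tert-butyl 2-(chloromethyl)-2-(furan-3-yl)malonate, via sodium enolate 4 (not isolated)
Conditions: NaH, DMF, 0 °C; then ICH2Cl, 0 °C → rt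
Reagents that add atoms: chloroiodomethane, ClCI
Why: SN2 alkylation of the stabilised malonate anion at the iodide end of the dihalide; C11 becomes quaternary, non-enolisable and non-stereogenic (two identical esters), and C13 is stored as a neopentyl chloride that resists SN2 and E2.

Step 3
Reactants: 6 benzyl acetoacetate
Product: 7 benzyl 2-diazo-3-oxobutanoate
Conditions: p-ABSA, Et3N, MeCN, 0 °C → rt
Reagents that add atoms: 4-acetamidobenzenesulfonyl azide (p-ABSA), CC(=O)Nc1ccc(cc1)S(=O)(=O)N=[N+]=[N-]
Why: Regitz diazo transfer to the active methylene of a 1,3-dicarbonyl compound.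

Step 4
Reactants: 7 benzyl 2-diazo-3-oxobutanoate
Product: 8 benzyl 3-[(tert-butyldimethylsilyl)oxy]-2-diazobut-3-enoate
Conditions: TBSOTf, Et3N, CH2Cl2, 0 °C
Reagents that add atoms: tert-butyldimethylsilyl triflate, CC(C)(C)[Si](C)(C)OS(=O)(=O)C(F)(F)F
Why: Soft enolisation and O-silylation of the acetyl group give the siloxyvinyl diazoacetate, the standard precursor of a donor/acceptor vinylcarbenoid.

Step 5
Reactants: 5 di-tert-butyl 2-(chloromethyl)-2-(furan-3-yl)malonate; 8 benzyl 3-[(tert-butyldimethylsilyl)oxy]-2-diazobut-3-enoate
Product: 10 benzyl 3-[(tert-butyldimethylsilyl)oxy]-6-Mal-8-oxabicyclo[3.2.1]octa-2,6-diene-2-carboxylate (bridgeheads are C9 and C6, ether bridge on the β face; C10 bears the ester, C1 the silyloxy group, C7 the Mal group), via divinylcyclopropane 9 (not isolated)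
Conditions: Rh2(PTAD)4 (1 mol %, one enantiomer, whichever gives 10 as drawn), hexane, 23 °C, slow addition of 8 (1.5 equiv)
Reagents that add atoms: none
Why: The catalyst turns 8 into a donor/acceptor siloxyvinyl carbenoid of divalent rhodium, which cyclopropanates the unsubstituted C8=C9 edge of furan 5 to the cis-divinylcyclopropane 9; 9 then undergoes a Cope rearrangement through the obligatory boat transition state, so the overall change is a formal [4+3] annulation that turns the flat furan into C6–C9 of the ring and its oxygen into the C6–O–C9 bridge. The closest known reaction type is the tandem cyclopropanation/Cope rearrangement of siloxyvinyldiazoacetates with furans and N-Boc-pyrroles (Davies [4+3]), which is highly enantioselective with Rh2(PTAD)4. The three-membered ring closes by [2+1] cycloaddition (bonds C9–C10 and C8–C10), and the seven-membered carbocycle by [3,3]-sigmatropic ring expansion that forms C5–C6 and breaks C8–C10. The new stereocentres are the bridgeheads C6 and C9; their relative configuration is fixed by the bridge, and their absolute configuration by the carbenoid face that the chiral carboxylate ligands expose in the cyclopropanation, which the Cope step transfers stereospecifically. The step needs site selectivity for the C8=C9 over the C6=C7 bond of the furan; the quaternary Mal group on C7 secures this by blocking the neighbouring α-carbon C6, so that the ester-bearing carbenoid carbon becomes C10 and the vinyl terminus becomes C5. It also needs annulation to win over unravelling of the furan to a dienone, which the siloxy donor (less zwitterionic character) and the non-polar solvent favour. The ester that the carbenoid brings is not wasted: it marks C10 for methylation in step 6 and is then removed.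

Step 6
Reactants: 10 bicyclic silyl enol ether
Product: 12 benzyl 2-methyl-3-oxo-6-Mal-8-oxabicyclo[3.2.1]oct-6-ene-2-carboxylate (methyl on C10, drawn exo), via caesium enolate 11 (not isolated)
Conditions: CsF, MeI, DMF, 0 °C → rt
Reagents that add atoms: iodomethane, CI
Why: Fluoride cleaves the silyl enol ether to the β-keto ester enolate, which is C-methylated regiospecifically at C10 (fluoride-triggered enolate alkylation); the configuration of this quaternary centre does not matter because step 7 resets it.

Step 7
Reactants: 12 methylated β-keto benzyl ester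
Product: 14 6β,9β-epoxy-10α-methyl-7α-Mal-cycloheptan-1-one (2-methyl-6-endo-Mal-8-oxabicyclo[3.2.1]octan-3-one, methyl equatorial), via keto acid 13 (not isolated)
Conditions: H2 (1 atm), Pd/C, EtOAc, rt; then toluene, 80 °C
Reagents that add atoms: none
Why: Hydrogenolysis of the benzyl ester and hydrogenation of C7=C8 from the exo (β) face, the usual face for 8-oxabicyclo[3.2.1]oct-6-enes, put H7 on the β face and the Mal group endo (α). The β-keto acid 13 then decarboxylates, and ketonisation by exo protonation gives the equatorial 10α-methyl ketone, which is also the thermodynamic epimer.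

Step 8
Reactants: 14 bicyclic ketone
Product: 16 6β,9β-epoxy-5β-hydroxy-10α-methyl-7α-Mal-cycloheptan-1-one, via potassium enolate 15 (not isolated)
Conditions: KN(SiMe3)2, THF, −78 °C; then 3-phenyl-2-(phenylsulfonyl)oxaziridine, −78 °C; NH4Cl (aq)
Reagents that add atoms: 3-phenyl-2-(phenylsulfonyl)oxaziridine (Davis reagent), O=S(=O)(N1OC1c1ccccc1)c1ccccc1
Why: Kinetic deprotonation removes the exo (axial) hydrogen of the CH2 group C5, not the methine hydrogen at C10. Davis hydroxylation then occurs on the exo (β) face of the enolate, because the endo face is closed by the Mal group and the two-carbon bridge, and gives the axial 5β-alcohol.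

Step 9
Reactants: 16 α-hydroxy ketone; 17 (R)-2-methylbutanoic acid
Product: 18 6β,9β-epoxy-10α-methyl-7α-Mal-1-oxocycloheptan-5β-yl (R)-2-methylbutanoate
Conditions: EDC·HCl, DMAP, CH2Cl2, 0 °C → rt
Reagents that add atoms: none
Why: Steglich esterification of the only hydroxyl group present; carbodiimide activation of an α-alkyl acid does not epimerise its stereocentre.

Step 10
Reactants: 19 (S)-pent-4-yn-2-ol
Product: 20 (S)-tert-butyldimethyl(pent-4-yn-2-yloxy)silane
Conditions: TBSCl, imidazole, DMF, rt
Reagents that add atoms: tert-butyldimethylsilyl chloride, CC(C)(C)[Si](C)(C)Cl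
Why: Standard silylation; the stereocentre (future C4, S) comes from the chiral pool and is not touched.

Step 11
Reactants: 20 silyl ether of the alkynol
Product: 22 (S)-[(4-bromopent-4-en-2-yl)oxy](tert-butyl)dimethylsilane, via bromovinylborane 21 (not isolated)
Conditions: B-bromo-9-BBN, CH2Cl2, 0 °C; then AcOH, 0 °C → rt
Reagents that add atoms: B-bromo-9-borabicyclo[3.3.1]nonane, BrB1C2CCCC1CCC2
Why: Markovnikov syn-bromoboration of the terminal alkyne (Hara–Suzuki haloboration) followed by protodeboronation gives the 2-bromo-1-alkene.

Step 12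
Reactants: 18 α-acyloxy ketone; 22 vinyl bromide
Product: 24 tertiary allylic alcohol (C1: OH α, 1-methylene-3-silyloxybutyl chain β; bridge and C5 ester unchanged), via vinyllithium 23 (not isolated)
Conditions: 22, t-BuLi (2 equiv per bromide), Et2O, −78 °C; then 18, LaCl3·2LiCl, THF, −78 °C; NH4Cl (aq)
Reagents that add atoms: none
Why: Bromine–lithium exchange gives 23, and the lanthanum salt promotes 1,2-addition over enolisation and favours the ketone over the esters. Attack comes from the exo (β) face of the C1 ketone, as in additions to tropinone and 8-oxabicyclo[3.2.1]octan-3-ones and reinforced here by the endo Mal group, so C1 gets OH α (axial) and the chain β. The trans-diaxial C1–O/C5–O arrangement prevents acyl migration.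

Step 13
Reactants: 24 tertiary allylic alcohol
Product: 26 α-ketol with the C2 ketone (6β,9β-epoxy bridge intact, C4 still silylated), via ozonide 25 (not isolated)
Conditions: O3, CH2Cl2, −78 °C; then Me2S, −78 °C → rt
Reagents that add atoms: ozone, [O-][O+]=O
Why: Ozonolysis of the only C=C bond with reductive work-up turns the 1,1-disubstituted alkene into the C2 ketone without touching any stereocentre.

Step 14
Reactants: 26 bridged α-ketol
Product: 28 α-carboxy-α-(chloromethyl) lactone with free 1-, 4- and 9-hydroxyls (C11 epimers), via lactone ester 27 (not isolated)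
Conditions: TfOH, CH2Cl2–HFIP, −20 → 0 °C; then TFA–H2O (9:1), 0 °C
Reagents that add atoms: none
Why: Acid-mediated cleavage of the bridged ether with neighbouring-group participation: the carbonyl oxygen of one endo tert-butyl ester attacks C6 from the α face (5-exo-tet, anti to the protonated bridge oxygen, helped by the quaternary C11), and the dioxacarbenium ion loses isobutene. Carbonyl-assisted opening of oxygen bridges in 7-oxanorbornanes and the opening of epoxides and iodonium ions by tert-butyl esters are the closest known cases. Inversion at C6 gives the cis-lactone (C6–O α, C7–C11 α) while the bridge oxygen stays on C9 as the β-hydroxyl; aqueous TFA then removes the second tert-butyl ester and the silyl ether.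

Step 15
Reactants: 28 carboxy(chloromethyl) lactone
Product: 30 target CNP0291806.3, via sodium carboxylate 29 (not isolated)
Conditions: NaHCO3, DMF–H2O, 50 °C
Reagents that add atoms: none
Why: Dehalodecarboxylation of a β-chloro carboxylate (Grob-type fragmentation, assisted by the lactone carbonyl) releases CO2 and chloride and forms the C11=C13 methylene; the stereocentre at C11 disappears and no other centre is touched.

## Compound list

1 | 3-bromofuran | Brc1ccoc1 | starting material
2 | di-tert-butyl malonate | CC(C)(C)OC(=O)CC(=O)OC(C)(C)C | starting material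
3 | di-tert-butyl 2-(furan-3-yl)malonate | CC(C)(C)OC(=O)C(c1ccoc1)C(=O)OC(C)(C)C | intermediate
4 | sodium enolate of 3 | CC(C)(C)OC(=O)C(c1ccoc1)=C([O-])OC(C)(C)C.[Na+] | intermediate
5 | di-tert-butyl 2-(chloromethyl)-2-(furan-3-yl)malonate | CC(C)(C)OC(=O)C(CCl)(c1ccoc1)C(=O)OC(C)(C)C | intermediate
6 | benzyl acetoacetate | CC(=O)CC(=O)OCc1ccccc1 | starting material
7 | benzyl 2-diazo-3-oxobutanoate | CC(=O)C(=[N+]=[N-])C(=O)OCc1ccccc1 | intermediate
8 | benzyl 3-[(tert-butyldimethylsilyl)oxy]-2-diazobut-3-enoate | C=C(O[Si](C)(C)C(C)(C)C)C(=[N+]=[N-])C(=O)OCc1ccccc1 | intermediate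
9 | benzyl 4-Mal-6-[1-(tert-butyldimethylsilyloxy)ethenyl]-2-oxabicyclo[3.1.0]hex-3-ene-6-carboxylate (vinyl group endo, ester exo) | O1C=C(C(CCl)(C(=O)OC(C)(C)C)C(=O)OC(C)(C)C)[C@H]2[C@@H]1[C@@]2(C(=O)OCc1ccccc1)C(=C)O[Si](C)(C)C(C)(C)C | intermediate
10 | benzyl 3-[(tert-butyldimethylsilyl)oxy]-6-Mal-8-oxabicyclo[3.2.1]octa-2,6-diene-2-carboxylate (6β,9β-ether bridge) | O1[C@H]2C(C(CCl)(C(=O)OC(C)(C)C)C(=O)OC(C)(C)C)=C[C@@H]1C(C(=O)OCc3ccccc3)=C(O[Si](C)(C)C(C)(C)C)C2 | intermediate
11 | caesium enolate of the β-keto ester from 10 | O1[C@H]2C(C(CCl)(C(=O)OC(C)(C)C)C(=O)OC(C)(C)C)=C[C@@H]1C(C(=O)OCc3ccccc3)=C([O-])C2.[Cs+] | intermediate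
12 | benzyl 2-methyl-3-oxo-6-Mal-8-oxabicyclo[3.2.1]oct-6-ene-2-carboxylate (methyl exo at C10) | O1[C@H]2C(C(CCl)(C(=O)OC(C)(C)C)C(=O)OC(C)(C)C)=C[C@@H]1[C@](C)(C(=O)OCc3ccccc3)C(=O)C2 | intermediate
13 | 2-methyl-3-oxo-6-endo-Mal-8-oxabicyclo[3.2.1]octane-2-carboxylic acid | O1[C@H]2[C@H](C(CCl)(C(=O)OC(C)(C)C)C(=O)OC(C)(C)C)C[C@@H]1[C@](C)(C(O)=O)C(=O)C2 | intermediate
14 | 6β,9β-epoxy-10α-methyl-7α-Mal-cycloheptan-1-one | O1[C@H]2[C@H](C(CCl)(C(=O)OC(C)(C)C)C(=O)OC(C)(C)C)C[C@@H]1[C@H](C)C(=O)C2 | intermediate
15 | potassium C1/C5 enolate of 14 | O1[C@H]2[C@H](C(CCl)(C(=O)OC(C)(C)C)C(=O)OC(C)(C)C)C[C@@H]1[C@H](C)C([O-])=C2.[K+] | intermediate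
16 | 6β,9β-epoxy-5β-hydroxy-10α-methyl-7α-Mal-cycloheptan-1-one | O1[C@H]2[C@H](C(CCl)(C(=O)OC(C)(C)C)C(=O)OC(C)(C)C)C[C@@H]1[C@H](C)C(=O)[C@H]2O | intermediate
17 | (R)-2-methylbutanoic acid | OC(=O)[C@H](C)CC | starting material
18 | 6β,9β-epoxy-10α-methyl-7α-Mal-1-oxocycloheptan-5β-yl (R)-2-methylbutanoate | O1[C@H]2[C@H](C(CCl)(C(=O)OC(C)(C)C)C(=O)OC(C)(C)C)C[C@@H]1[C@H](C)C(=O)[C@H]2OC(=O)[C@H](C)CC | intermediate
19 | (S)-pent-4-yn-2-ol | C#CC[C@H](C)O | starting material
20 | (S)-tert-butyldimethyl(pent-4-yn-2-yloxy)silane | C#CC[C@H](C)O[Si](C)(C)C(C)(C)C | intermediate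
21 | (Z)-B-[2-bromo-4-(tert-butyldimethylsilyloxy)pent-1-enyl]-9-borabicyclo[3.3.1]nonane (4S) | Br/C(C[C@H](C)O[Si](C)(C)C(C)(C)C)=C\B1C2CCCC1CCC2 | intermediate
22 | (S)-[(4-bromopent-4-en-2-yl)oxy](tert-butyl)dimethylsilane | C=C(Br)C[C@H](C)O[Si](C)(C)C(C)(C)C | intermediate
23 | (S)-[4-(tert-butyldimethylsilyloxy)pent-1-en-2-yl]lithium | [Li]C(=C)C[C@H](C)O[Si](C)(C)C(C)(C)C | intermediate
24 | 6β,9β-epoxy-1α-hydroxy-10α-methyl-7α-Mal-1β-[(S)-4-(tert-butyldimethylsilyloxy)pent-1-en-2-yl]cycloheptan-5β-yl (R)-2-methylbutanoate | O1[C@H]2[C@H](C(CCl)(C(=O)OC(C)(C)C)C(=O)OC(C)(C)C)C[C@@H]1[C@H](C)[C@@](O)(C(=C)C[C@H](C)O[Si](C)(C)C(C)(C)C)[C@H]2OC(=O)[C@H](C)CC | intermediate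
25 | secondary ozonide (1,2,4-trioxolane) of 24, epimers at the ozonide carbon | O1[C@H]2[C@H](C(CCl)(C(=O)OC(C)(C)C)C(=O)OC(C)(C)C)C[C@@H]1[C@H](C)[C@@](O)(C3(C[C@H](C)O[Si](C)(C)C(C)(C)C)OOCO3)[C@H]2OC(=O)[C@H](C)CC | intermediate
26 | 6β,9β-epoxy-1α-hydroxy-10α-methyl-7α-Mal-1β-[(S)-3-(tert-butyldimethylsilyloxy)butanoyl]cycloheptan-5β-yl (R)-2-methylbutanoate | O1[C@H]2[C@H](C(CCl)(C(=O)OC(C)(C)C)C(=O)OC(C)(C)C)C[C@@H]1[C@H](C)[C@@](O)(C(=O)C[C@H](C)O[Si](C)(C)C(C)(C)C)[C@H]2OC(=O)[C@H](C)CC | intermediate
27 | ring-opened cis-lactone still bearing one tert-butyl ester and the silyl ether (C11 epimers; 9β-OH free) | CC(C)(C)OC(=O)C1(CCl)C(=O)O[C@@H]2[C@H]1C[C@@H](O)[C@H](C)[C@@](O)(C(=O)C[C@H](C)O[Si](C)(C)C(C)(C)C)[C@H]2OC(=O)[C@H](C)CC | intermediate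
28 | 11-carboxy-11-(chloromethyl) analogue of the target (C11 epimers), i.e. the target with C(CO2H)(CH2Cl) in place of C=CH2 | OC(=O)C1(CCl)C(=O)O[C@@H]2[C@H]1C[C@@H](O)[C@H](C)[C@@](O)(C(=O)C[C@H](C)O)[C@H]2OC(=O)[C@H](C)CC | intermediate
29 | sodium carboxylate of 28 | [Na+].[O-]C(=O)C1(CCl)C(=O)O[C@@H]2[C@H]1C[C@@H](O)[C@H](C)[C@@](O)(C(=O)C[C@H](C)O)[C@H]2OC(=O)[C@H](C)CC | intermediate
30 | CNP0291806.3: cis-fused α-methylene-γ-lactone with 1α,9β-dihydroxy, 10α-methyl, 1β-[(S)-3-hydroxybutanoyl] and 5β-[(R)-2-methylbutanoyloxy] groups | C=C1C(=O)O[C@@H]2[C@H]1C[C@@H](O)[C@H](C)[C@@](O)(C(=O)C[C@H](C)O)[C@H]2OC(=O)[C@H](C)CC | target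

## Step count and least certain steps

Total: 15 steps. Longest linear sequence: 11 steps (1, 2, 5, 6, 7, 8, 9, 12, 13, 14, 15). The diazo partner (steps 3 and 4) and the side-chain bromide (steps 10 and 11) are two-step branches.

**Step 5 (key step).** Three things may go wrong. The carbenoid may attack the substituted edge of the furan, because the ring carbon next to the Mal group is the more electron-rich α-position. The furan may open to a dienone through a zwitterion instead of closing the cyclopropane. The enantioselectivity may be low with a benzyl ester and a hindered furan.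
Fallback: the cationic [4+3] cycloaddition. From 5, the 1-methyl-2-oxyallyl cation generated from 1,3-dibromobutan-2-one and Et2Zn should give the racemic 10α-methyl-7-Mal-oxabicyclooctenone F1 in one step. Hydrogenation (H2, Pd/C) rejoins the route at 14 as the racemate. Steps 8 and 9 then give 18 together with the diastereomeric ester F2, which are separated by chromatography, so the route is enantiopure again from 18. This replaces carbenoid chemistry by an oxyallyl cation and catalyst control by a resolution with the acid that the target needs anyway.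

**Step 14.** The ether may not open at C6 under acid mild enough for the side chain. C6 is hindered and deactivated by the neighbouring acyloxy group. The ester carbonyl could instead reach C9 through a six-membered transition state. The β-hydroxy ketone could dehydrate, or the tertiary ketol could shift, if stronger acid or heat is needed.
Fallback: open the bridge before the side chain exists. From 18, which has no sensitive group and tolerates forcing acid (TfOH with warming, then TFA), the same lactonisation gives keto lactone acid F3. Excess vinyllithium 23 with LaCl3·2LiCl (the carboxylate and alkoxide form first and are inert) should add to the C1 ketone from the β face, away from the α-oriented cis-lactone and C10 methyl, to give allylic alcohol F4. Ozonolysis gives ketol F5, and HF·pyridine returns to 28. The price is that C1 is then set by substrate control on the monocycle, not by the bicyclic template.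

**Step 12.** The ketone is flanked by an axial acyloxy group on the exo face and by the Mal group on the endo face, so enolisation or attack on the neighbouring ester may outrun addition. Base may also epimerise the α-acyloxy centre C5.
Fallback: bring the C5 ester in after the addition, by epoxide opening; this also bypasses steps 8 and 9. From 14, KN(SiMe3)2 and then N-bromosuccinimide should give the 5β-bromo ketone F6. Reagent 23 with LaCl3·2LiCl adds from the β face, and the 1α-alkoxide displaces the trans-diaxial bromide to give the 1α,5α-epoxide F7. The caesium salt of 17 (Cs2CO3, DMF, 80 °C) opens F7 at the secondary carbon C5 with inversion (trans-diaxial opening) and gives 24 directly.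

**Step 15.** Warm aqueous base may cause retro-aldol cleavage or dehydration of the β-hydroxy ketone, or oxa-Michael addition of a hydroxyl to the new methylene lactone, before the chloride fragmentation is complete.
Fallback: separate the two events. From 28, heating in toluene (90 °C) without base decarboxylates the malonic-type acid to the α-chloromethyl lactone F8. Et3N in CH2Cl2 at 0 °C then eliminates HCl through the lactone enolate (E1cB) to give 30.

## Further compounds

F1 | step 5 | racemic 2-methyl-6-Mal-8-oxabicyclo[3.2.1]oct-6-en-3-one (methyl equatorial; one enantiomer drawn) | O1[C@H]2C(C(CCl)(C(=O)OC(C)(C)C)C(=O)OC(C)(C)C)=C[C@@H]1[C@H](C)C(=O)C2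
F2 | step 5 | diastereomer of 18 built on the enantiomeric bicycle | O1[C@@H]2[C@@H](C(CCl)(C(=O)OC(C)(C)C)C(=O)OC(C)(C)C)C[C@H]1[C@@H](C)C(=O)[C@@H]2OC(=O)[C@H](C)CC
F3 | step 14 | 1-oxo cis-lactone acid with 9β-hydroxyl and the 5β ester (C11 epimers) | OC(=O)C1(CCl)C(=O)O[C@@H]2[C@H]1C[C@@H](O)[C@H](C)C(=O)[C@H]2OC(=O)[C@H](C)CC
F4 | step 14 | 1α-hydroxy-1β-[(S)-4-(tert-butyldimethylsilyloxy)pent-1-en-2-yl] lactone acid | OC(=O)C1(CCl)C(=O)O[C@@H]2[C@H]1C[C@@H](O)[C@H](C)[C@@](O)(C(=C)C[C@H](C)O[Si](C)(C)C(C)(C)C)[C@H]2OC(=O)[C@H](C)CC
F5 | step 14 | 4-O-silyl ether of 28 | OC(=O)C1(CCl)C(=O)O[C@@H]2[C@H]1C[C@@H](O)[C@H](C)[C@@](O)(C(=O)C[C@H](C)O[Si](C)(C)C(C)(C)C)[C@H]2OC(=O)[C@H](C)CC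
F6 | step 12 | 5β-bromo-6β,9β-epoxy-10α-methyl-7α-Mal-cycloheptan-1-one | O1[C@H]2[C@H](C(CCl)(C(=O)OC(C)(C)C)C(=O)OC(C)(C)C)C[C@@H]1[C@H](C)C(=O)[C@H]2Br
F7 | step 12 | 1α,5α-epoxide with the 1β side-chain alkene (6β,9β-ether bridge intact) | O1[C@H]2[C@H](C(CCl)(C(=O)OC(C)(C)C)C(=O)OC(C)(C)C)C[C@@H]1[C@H](C)[C@]3(C(=C)C[C@H](C)O[Si](C)(C)C(C)(C)C)O[C@H]23
F8 | step 15 | 11-(chloromethyl) lactone, i.e. 28 without the carboxyl group (C11 epimers) | ClCC1C(=O)O[C@@H]2[C@H]1C[C@@H](O)[C@H](C)[C@@](O)(C(=O)C[C@H](C)O)[C@H]2OC(=O)[C@H](C)CC
A1 | alternative 1 | open-chain ω-formyl 2-(bromomethyl)enoate with silyl-protected hydroxyls | COC(=O)C(CBr)=CC[C@@H](O[Si](CC)(CC)CC)[C@H](C)[C@@](O[Si](C)(C)C)(C(=O)C[C@H](C)O[Si](C)(C)C(C)(C)C)[C@H](C=O)OC(=O)[C@H](C)CC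
A2 | alternative 2 | 2-(benzyloxy)-6-methyl-8-oxabicyclo[3.2.1]oct-6-en-3-one (bridge joins C5 and C9; benzyloxy equatorial on C6) | c1ccccc1CO[C@@H]2C(=O)C[C@@H]1C(C)=C[C@H]2O1
A3 | alternative 3 | 6,7-dioxabicyclo[3.2.2]non-8-ene (meso endoperoxide) | O1OC2CCCC1C=C2
A4 | alternative 3 | (R)-4-hydroxycyclohept-2-en-1-one | O=C1C=C[C@H](O)CCC1
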